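**Plan**
- Retrosynthesis: remove the acetate and cut C12–C13 (Suzuki coupling), then C8–O (from a C8=C17 methylidene), then C4–C18 (γ-hydroxymethylation). Next cut C5–C10 and C2–C3 together to reach an acyclic keto-enal, then C9–C10 (allylic alkylation) and C8–C9 (Stille coupling), back to 6-methylhept-5-en-2-one.
- Enabling feature: in ring A the opposite bonds C2–C3 and C5–C10 both flank C1. A carbonyl at C1 makes C2 and C10 its two α-carbons, and C3–C4–C5 can be an enal (C3 aldehyde, C5 β-carbon). Because C5–C10 is also the ring-fusion bond and C6–C9 are already a chain, one Michael–aldol event closes rings B and A together.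
- Forward: the chain is built first (steps 1–7), both rings form in step 8, then C18, removal of the C1 oxygen, the 8-OH, the side chain and the acetate.
- Stereochemistry: C9 from ligand control in the Ir-catalysed allylic alkylation; C10 and C5 from C9 through the chair transition state of step 8; C4 by attack anti to the axial C10 methyl; C8 by α-face epoxidation; 13E from the alkenyl iodide.

Key step: step 8

Assumption: compounds 4, 8 and 22 and the phosphoramidite ligand are bought; atoms of all intermediates carry labdane numbers (C18 = the 4α CH2O carbon, trans to the C10 methyl; C19 = 4β-CH3).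

**Step 1**
Reactants: 1 6-methylhept-5-en-2-one
Product: 3 6-methylhepta-1,5-dien-2-yl trifluoromethanesulfonate, via lithium enolate 2 (not isolated)
Conditions: LiN(iPr)2 (1.1 equiv), THF, −78 °C; then PhNTf2, −78 to 0 °C; aq. NH4Cl
Reagents that add atoms: N-phenylbis(trifluoromethanesulfonimide), O=S(=O)(N(c1ccccc1)S(=O)(=O)C(F)(F)F)C(F)(F)F
Why: Kinetic deprotonation of the methyl ketone at the methyl group and O-sulfonylation of the terminal enolate (enol triflate synthesis) fix the 1,1-disubstituted alkene that becomes C8=C17.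

**Step 2**
Reactants: 3 6-methylhepta-1,5-dien-2-yl trifluoromethanesulfonate; 4 (2E)-3-(tributylstannyl)prop-2-en-1-ol
Product: 5 (2E)-8-methyl-4-methylidenenona-2,7-dien-1-ol
Conditions: Pd(PPh3)4 (5 mol %), LiCl (3 equiv), THF, 65 °C
Reagents that add atoms: none
Why: Stille coupling of an alkenyl triflate with an alkenylstannane joins C8 to C9 with retention of the E geometry and tolerates the free hydroxyl.

**Step 3**
Reactants: 5 (2E)-8-methyl-4-methylidenenona-2,7-dien-1-ol
Product: 6 methyl (2E)-8-methyl-4-methylidenenona-2,7-dien-1-yl carbonate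
Conditions: ClCO2Me, pyridine, CH2Cl2, 0 °C
Reagents that add atoms: methyl chloroformate, COC(=O)Cl
Why: Acylation of the primary allylic alcohol with a chloroformate installs the carbonate leaving group needed for the allyl-metal step.

**Step 4**
Reactants: 6 methyl (2E)-8-methyl-4-methylidenenona-2,7-dien-1-yl carbonate
Product: 7 methyl (2E,7E)-9-hydroxy-8-methyl-4-methylidenenona-2,7-dien-1-yl carbonate
Conditions: SeO2 (0.2 equiv), t-BuOOH (3 equiv), salicylic acid (0.1 equiv), CH2Cl2, 0 to 20 °C
Reagents that add atoms: selenium dioxide, O=[Se]=O; tert-butyl hydroperoxide (reoxidant), CC(C)(C)OO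
Why: Catalytic SeO2 allylic oxidation (ene reaction, then [2,3]-sigmatropic shift) attacks the most electron-rich trisubstituted alkene at its E-methyl group, so the future C3 oxygen is placed before any stereocentre or doubly allylic C–H exists.

**Step 5**
Reactants: 7 methyl (2E,7E)-9-hydroxy-8-methyl-4-methylidenenona-2,7-dien-1-yl carbonate; 8 methyl 2-methyl-3-oxobutanoate
Product: 9 methyl (3S,7E)-2-acetyl-3-ethenyl-9-hydroxy-2,8-dimethyl-4-methylidenenon-7-enoate (both C2 epimers)
Conditions: [Ir(cod)Cl]2 (2 mol %), (Sa,S,S)-O,O′-(1,1′-binaphthalene-2,2′-diyl) N,N-bis(1-phenylethyl)phosphoramidite (4 mol %), TBD (10 mol %), THF, 25 °C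
Reagents that add atoms: none
Why: Ir-catalysed asymmetric allylic alkylation with a stabilised enolate attacks the allyl terminus bearing the alkenyl group (branched product) and the phosphoramidite selects the face, which sets labdane C9; the ligand antipode is chosen by analogy with aryl- and alkenyl-substituted allyl carbonates, and the C10 centre is of no consequence because it is enolised in step 8.

**Step 6**
Reactants: 9 methyl (3S,7E)-2-acetyl-3-ethenyl-9-hydroxy-2,8-dimethyl-4-methylidenenon-7-enoate
Product: 10 (4R,8E)-4-ethenyl-10-hydroxy-3,9-dimethyl-5-methylidenedec-8-en-2-one (both C3 epimers)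
Conditions: LiCl (2 equiv), H2O (2 equiv), DMSO, 140 °C
Reagents that add atoms: none
Why: Krapcho demethoxycarbonylation (chloride SN2 at the ester methyl, then loss of CO2) removes the activating ester under near-neutral conditions that touch neither C9 nor the 1,4-diene.

**Step 7**
Reactants: 10 (4R,8E)-4-ethenyl-10-hydroxy-3,9-dimethyl-5-methylidenedec-8-en-2-one
Product: 11 (2E,7R)-7-ethenyl-2,8-dimethyl-6-methylidene-9-oxodec-2-enal (both C8 epimers)
Conditions: MnO2 (15 equiv), CH2Cl2, 25 °C
Reagents that add atoms: none
Why: MnO2 oxidises only the allylic alcohol and gives the (E)-enal that serves as the C3–C4–C5 electrophile.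

**Step 8**
Reactants: 11 (2E,7R)-7-ethenyl-2,8-dimethyl-6-methylidene-9-oxodec-2-enal
Product: 14 13,14,15,16,19-pentanorlabda-2,8(17),11-trien-1-one (trans-fused; 4α-methyl; 5α-H; 9α-H; 10β-methyl), via Michael adduct keto aldehyde 12 (not isolated), via aldol adduct 13 (not isolated)
Conditions: KOH (0.5 equiv), MeOH, 0.01 M, 0 to 40 °C
Reagents that add atoms: none
Why: Hydroxide equilibrates the ketone enolates; the C10 enolate adds to C5 of the tethered (E)-enal (Michael addition, 6-exo-trig, closes ring B and makes the ring-fusion bond C5–C10), then C2, now the only enolisable ketone position, adds to the C3 aldehyde (aldol, 6-enolexo-exo-trig, closes ring A and makes C2–C3) and E1cB loss of water gives the C2=C3 enone, which pulls the reversible steps forward. The closest known reaction type is the Robinson-type Michael–aldol condensation of a ketone with an enal to a cyclohexenone (a [3+3] annulation), run here within one chain so that both rings form. C10 is controlled by allylic 1,3-strain in the chair transition state: the C9–H bond lies in the enolate plane next to C1, the C8 tether delivers C5 to one face, and the C10 methyl therefore becomes axial and cis to the equatorial C9 vinyl group. C5 is controlled by the same chair, in which the enal arm is equatorial, so H5 ends trans to the C10 methyl and the two arms that close ring A are trans-diequatorial, which should give the trans-decalin; C4 forms as an epimerisable centre (equatorial methyl expected) that step 9 flattens again. The step needs regioselectivity between the C10 and C2 enolates, secured by ring size (C2 could only close an eight-membered ring in the Michael step or a ten-membered ring in an early aldol), and chemoselectivity against intermolecular aldol reactions, secured by high dilution and the α-methyl, β-alkyl substitution of the enal; keeping C8 as a methylidene instead of the carbinol removes a 1,3-diaxial methyl–methyl clash from this transition state.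

**Step 9**
Reactants: 14 13,14,15,16,19-pentanorlabda-2,8(17),11-trien-1-one
Product: 16 18-hydroxy-13,14,15,16-tetranorlabda-2,8(17),11-trien-1-one, via trimethylsilyl dienol ether 15 (not isolated)
Conditions: Me3SiOTf, Et3N, CH2Cl2, 0 °C; concentrate; then 37 % aq. HCHO, Yb(OTf)3 (10 mol %), THF/H2O, 25 °C
Reagents that add atoms: formaldehyde, C=O
Why: Soft enolisation can only remove H4 (C10 has no hydrogen) and gives the through-conjugated silyl dienol ether, and a vinylogous Mukaiyama aldol with formaldehyde under water-tolerant Lewis acid catalysis should attack the γ-carbon C4 from the α-face, anti to the axial C10 methyl, giving the 4α-CH2OH/4β-CH3 quaternary centre and returning the C2=C3 enone.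

**Step 10**
Reactants: 16 18-hydroxy-13,14,15,16-tetranorlabda-2,8(17),11-trien-1-one
Product: 17 18-hydroxy-13,14,15,16-tetranorlabda-8(17),11-dien-1-one
Conditions: [(Ph3P)CuH]6 (0.4 equiv), H2O (2 equiv), benzene, 25 °C
Reagents that add atoms: none
Why: Conjugate reduction with the copper hydride cluster delivers hydride to C3 of the enone only and leaves the vinyl and methylidene groups and the doubly allylic C9–H untouched.

**Step 11**
Reactants: 17 18-hydroxy-13,14,15,16-tetranorlabda-8(17),11-dien-1-one
Product: 19 13,14,15,16-tetranorlabda-8(17),11-dien-18-ol, via tosylhydrazone 18 (not isolated)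
Conditions: TsNHNH2, EtOH, 70 °C; concentrate; then catecholborane (3 equiv), CHCl3, 0 °C; then NaOAc·3H2O, 60 °C
Reagents that add atoms: none
Why: Tosylhydrazone formation, hydride reduction with catecholborane and acetate-induced loss of sulfinate and N2 is a mild variant of the Wolff–Kishner reduction that takes C1=O to CH2 without the hot alkali that would conjugate the 1,4-diene through C9.

**Step 12**
Reactants: 19 13,14,15,16-tetranorlabda-8(17),11-dien-18-ol
Product: 20 8α,17-epoxy-13,14,15,16-tetranorlabd-11-en-18-ol
Conditions: mCPBA (1.05 equiv), NaHCO3, CH2Cl2, −10 °C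
Reagents that add atoms: 3-chloroperoxybenzoic acid, O=C(OO)c1cccc(Cl)c1
Why: Peracid epoxidation is faster at the 1,1-disubstituted C8=C17 alkene than at the vinyl group and should come from the α-face, opposite the axial C10 methyl, which sets the C8 oxygen α.

**Step 13**
Reactants: 20 8α,17-epoxy-13,14,15,16-tetranorlabd-11-en-18-ol
Product: 21 13,14,15,16-tetranorlabd-11-ene-8α,18-diol
Conditions: LiAlH4, THF, 0 to 40 °C
Reagents that add atoms: none
Why: Hydride opens the spiro-epoxide at the primary carbon C17 (SN2), leaving the tertiary 8α-alcohol and an axial 8β-methyl as in the target.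

**Step 14**
Reactants: 21 13,14,15,16-tetranorlabd-11-ene-8α,18-diol; 22 ethyl (2E)-3-iodobut-2-enoate
Product: 24 ethyl 8α,18-dihydroxylabd-13E-en-15-oate, via B-alkyl-9-BBN adduct 23 (not isolated)
Conditions: 9-BBN (3.5 equiv), THF, 0 to 25 °C; then 22, PdCl2(dppf) (5 mol %), K3PO4 (3 M aq.), DMF, 25 °C
Reagents that add atoms: none
Why: Anti-Markovnikov hydroboration of the vinyl group and B-alkyl Suzuki–Miyaura coupling with the (E)-alkenyl iodide form C12–C13 with retention of alkene geometry, so the 13E enoate is made directly; the hydroxyls only consume extra borane.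

**Step 15**
Reactants: 24 ethyl 8α,18-dihydroxylabd-13E-en-15-oate
Product: 25 8α,18-dihydroxylabd-13E-en-15-oic acid
Conditions: LiOH, THF/MeOH/H2O, 45 °C; then aq. HCl to pH 3
Reagents that add atoms: lithium hydroxide, [Li+].[OH-]
Why: Saponification of the ethyl ester gives the free acid, and no other group is base-labile at this stage.

**Step 16**
Reactants: 25 8α,18-dihydroxylabd-13E-en-15-oic acid
Product: 26 18-acetoxy-8α-hydroxylabd-13E-en-15-oic acid (target)
Conditions: Ac2O (1.3 equiv), pyridine, 0 to 20 °C; aq. NaHCO3 work-up, then mild acidification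
Reagents that add atoms: acetic anhydride, CC(=O)OC(C)=O
Why: Acetylation is selective for the primary C18 hydroxyl over the hindered tertiary C8 hydroxyl, and any mixed anhydride at C15 is hydrolysed in the bicarbonate work-up.

**Compound list**
1 | 6-methylhept-5-en-2-one | CC(=O)CCC=C(C)C | starting material
2 | lithium 6-methylhepta-1,5-dien-2-olate | [Li+].[O-]C(=C)CCC=C(C)C | intermediate
3 | 6-methylhepta-1,5-dien-2-yl trifluoromethanesulfonate | C=C(OS(=O)(=O)C(F)(F)F)CCC=C(C)C | intermediate
4 | (2E)-3-(tributylstannyl)prop-2-en-1-ol | OC/C=C/[Sn](CCCC)(CCCC)CCCC | starting material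
5 | (2E)-8-methyl-4-methylidenenona-2,7-dien-1-ol | OC/C=C/C(=C)CCC=C(C)C | intermediate
6 | methyl (2E)-8-methyl-4-methylidenenona-2,7-dien-1-yl carbonate | COC(=O)OC/C=C/C(=C)CCC=C(C)C | intermediate
7 | methyl (2E,7E)-9-hydroxy-8-methyl-4-methylidenenona-2,7-dien-1-yl carbonate | COC(=O)OC/C=C/C(=C)CC/C=C(\C)CO | intermediate
8 | methyl 2-methyl-3-oxobutanoate | COC(=O)C(C)C(C)=O | starting material
9 | methyl (3S,7E)-2-acetyl-3-ethenyl-9-hydroxy-2,8-dimethyl-4-methylidenenon-7-enoate (C2 epimers) | COC(=O)C(C)(C(C)=O)[C@@H](C=C)C(=C)CC/C=C(\C)CO | intermediate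
10 | (4R,8E)-4-ethenyl-10-hydroxy-3,9-dimethyl-5-methylidenedec-8-en-2-one (C3 epimers) | CC(=O)C(C)[C@@H](C=C)C(=C)CC/C=C(\C)CO | intermediate
11 | (2E,7R)-7-ethenyl-2,8-dimethyl-6-methylidene-9-oxodec-2-enal (C8 epimers) | CC(=O)C(C)[C@@H](C=C)C(=C)CC/C=C(\C)C=O | intermediate
12 | 2-(2-acetyl-3-ethenyl-2-methyl-4-methylidenecyclohexyl)propanal (ring B closed; acetyl and propanal arms trans; ring methyl cis to vinyl) | CC(=O)[C@]1(C)[C@@H](C=C)C(=C)CC[C@H]1C(C)C=O | intermediate
13 | 3-hydroxy-13,14,15,16,19-pentanorlabda-8(17),11-dien-1-one (C3 and C4 epimers) | CC1C(O)CC(=O)[C@]2(C)[C@@H](C=C)C(=C)CC[C@@H]12 | intermediate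
14 | 13,14,15,16,19-pentanorlabda-2,8(17),11-trien-1-one (4α-methyl; 5α-H; 9α-H; 10β-methyl) | C[C@@H]1C=CC(=O)[C@]2(C)[C@@H](C=C)C(=C)CC[C@@H]12 | intermediate
15 | 1-(trimethylsilyloxy)-13,14,15,16,19-pentanorlabda-1,3,8(17),11-tetraene | CC1=CC=C(O[Si](C)(C)C)[C@]2(C)[C@@H](C=C)C(=C)CC[C@@H]12 | intermediate
16 | 18-hydroxy-13,14,15,16-tetranorlabda-2,8(17),11-trien-1-one | OC[C@]1(C)C=CC(=O)[C@]2(C)[C@@H](C=C)C(=C)CC[C@@H]12 | intermediate
17 | 18-hydroxy-13,14,15,16-tetranorlabda-8(17),11-dien-1-one | OC[C@]1(C)CCC(=O)[C@]2(C)[C@@H](C=C)C(=C)CC[C@@H]12 | intermediate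
18 | 4-methylbenzenesulfonylhydrazone of 17 | OC[C@]1(C)CCC(=NNS(=O)(=O)c3ccc(C)cc3)[C@]2(C)[C@@H](C=C)C(=C)CC[C@@H]12 | intermediate
19 | 13,14,15,16-tetranorlabda-8(17),11-dien-18-ol | OC[C@]1(C)CCC[C@]2(C)[C@@H](C=C)C(=C)CC[C@@H]12 | intermediate
20 | 8α,17-epoxy-13,14,15,16-tetranorlabd-11-en-18-ol | OC[C@]1(C)CCC[C@]2(C)[C@@H](C=C)[C@]3(OC3)CC[C@@H]12 | intermediate
21 | 13,14,15,16-tetranorlabd-11-ene-8α,18-diol | OC[C@]1(C)CCC[C@]2(C)[C@@H](C=C)[C@](C)(O)CC[C@@H]12 | intermediate
22 | ethyl (2E)-3-iodobut-2-enoate | C/C(I)=C\C(=O)OCC | starting material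
23 | 12-(9-borabicyclo[3.3.1]nonan-9-yl)-13,14,15,16-tetranorlabdane-8α,18-diol | OC[C@]1(C)CCC[C@]2(C)[C@@H](CCB3C4CCCC3CCC4)[C@](C)(O)CC[C@@H]12 | intermediate
24 | ethyl 8α,18-dihydroxylabd-13E-en-15-oate | OC[C@]1(C)CCC[C@]2(C)[C@@H](CC/C(C)=C/C(=O)OCC)[C@](C)(O)CC[C@@H]12 | intermediate
25 | 8α,18-dihydroxylabd-13E-en-15-oic acid | OC[C@]1(C)CCC[C@]2(C)[C@@H](CC/C(C)=C/C(=O)O)[C@](C)(O)CC[C@@H]12 | intermediate
26 | 18-acetoxy-8α-hydroxylabd-13E-en-15-oic acid | CC(=O)OC[C@]1(C)CCC[C@]2(C)[C@@H](CC/C(C)=C/C(=O)O)[C@](C)(O)CC[C@@H]12 | target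

Total step count: 16. Longest linear sequence: 16 steps (1 to 26).

**Steps most likely to fail**

Step 8. Under equilibrating base the wrong enolate may react, the C10 configuration may be poorly controlled, or the enal may self-condense. The fallback sets out from 11 and separates the two bond formations. The aldehyde is converted into the dimethyl acetal F1 (HC(OMe)3, MeOH, pyridinium tosylate). The more substituted trimethylsilyl enol ether of the ketone F2 is then made (Me3SiCl, Et3N, DMF, 110 °C). Ring B is closed by a Me3SiOTf-catalysed intramolecular Mukaiyama–Michael addition onto the allylic acetal (attack at C5, six-membered ring). Acid hydrolysis of the resulting enol ether gives the keto aldehyde 12 as an isolated compound, and a separate aldol condensation (KOH, MeOH) closes ring A, rejoining the route at 14.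

Step 9. The formaldehyde may attack C2 (α) instead of C4 (γ), or facial selectivity at the crowded γ-carbon may be poor. The fallback sets out from 14 and moves the carbonyl so that C4 becomes an ordinary α′-position. Nucleophilic epoxidation (H2O2, NaOH, MeOH, 0 °C) gives the epoxy ketone F3. Wharton transposition (N2H4·H2O, AcOH, MeOH) gives the allylic alcohol F4, and MnO2 oxidation gives the transposed enone F5 (C3 ketone, C1=C2). The kinetic enolate (LiN(iPr)2, THF, −78 °C) is trapped with monomeric formaldehyde anti to the C10 methyl to give the hydroxymethyl enone F6. Conjugate reduction with [(Ph3P)CuH]6 gives the saturated hydroxy ketone F7, and the tosylhydrazone/catecholborane reduction of step 11 removes the C3 ketone, rejoining the route at 19.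

Step 5. Attack may occur at the wrong allyl terminus, or facial selectivity may be low with the branched alkenyl substituent. The fallback sets out from 5 and sets C9 by a sigmatropic shift instead. Esterification with propanoyl chloride and pyridine gives the dienyl propanoate F8. An enantioselective Ireland–Claisen rearrangement through the boron enolate made with a chiral 1,2-diphenylethylenediamine-derived bromoborane and i-Pr2NEt (chair transition state; C9–C10 bond and vinyl group formed together) gives the acid F9. MeLi (2.2 equiv) converts this to the methyl ketone F10, and SeO2/t-BuOOH oxidation of the prenyl E-methyl group as in step 4 rejoins the route at 10.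

**Further compounds**
F1 | step 8 | (4R,8E)-4-ethenyl-10,10-dimethoxy-3,9-dimethyl-5-methylidenedec-8-en-2-one | CC(=O)C(C)[C@@H](C=C)C(=C)CC/C=C(\C)C(OC)OC
F2 | step 8 | trimethylsilyl enol ether of F1 (C2=C3 enol ether of the ketone) | CC(O[Si](C)(C)C)=C(C)[C@@H](C=C)C(=C)CC/C=C(\C)C(OC)OC
F3 | step 9 | 2,3-epoxy-13,14,15,16,19-pentanorlabda-8(17),11-dien-1-one | C[C@@H]1C3OC3C(=O)[C@]2(C)[C@@H](C=C)C(=C)CC[C@@H]12
F4 | step 9 | 13,14,15,16,19-pentanorlabda-1,8(17),11-trien-3-ol | C[C@@H]1C(O)C=C[C@]2(C)[C@@H](C=C)C(=C)CC[C@@H]12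
F5 | step 9 | 13,14,15,16,19-pentanorlabda-1,8(17),11-trien-3-one | C[C@@H]1C(=O)C=C[C@]2(C)[C@@H](C=C)C(=C)CC[C@@H]12
F6 | step 9 | 18-hydroxy-13,14,15,16-tetranorlabda-1,8(17),11-trien-3-one | OC[C@]1(C)C(=O)C=C[C@]2(C)[C@@H](C=C)C(=C)CC[C@@H]12
F7 | step 9 | 18-hydroxy-13,14,15,16-tetranorlabda-8(17),11-dien-3-one | OC[C@]1(C)C(=O)CC[C@]2(C)[C@@H](C=C)C(=C)CC[C@@H]12
F8 | step 5 | (2E)-8-methyl-4-methylidenenona-2,7-dien-1-yl propanoate | CCC(=O)OC/C=C/C(=C)CCC=C(C)C
F9 | step 5 | (3R)-3-ethenyl-2,8-dimethyl-4-methylidenenon-7-enoic acid | OC(=O)C(C)[C@@H](C=C)C(=C)CCC=C(C)C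
F10 | step 5 | (4R)-4-ethenyl-3,9-dimethyl-5-methylidenedec-8-en-2-one | CC(=O)C(C)[C@@H](C=C)C(=C)CCC=C(C)C
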